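The cyclohexane ring is read as a Diels–Alder adduct. Ring numbering: C1 quaternary (methyl, vinyl), C2 (isopropenyl), C3 (carbinol), C4 (side chain), C5, C6. The trans carbon substituents on C1 and C2 map onto an (E)-2-methyl-4-oxoenoate, and the C3 oxygen onto a 1-silyloxybutadiene. One catalytic enantioselective cycloaddition forms C1–C6 and C2–C3, sets the quaternary centre and C2, and oxygenates C3. Ester and ketone then become vinyl and isopropenyl; the C3 oxygen becomes an enone whose reductive aldol addition to 2,2-dimethyl-1,3-dioxan-5-one installs the C4 side chain, and a hydroxyl-directed reduction sets C3. The key-step precursors are two small acyclic compounds, each made in one step.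

Key step: step 3

Remark on numbering: in the Why lines, C1–C6 always mean the ring positions of the target as defined above; the names of intermediates use their own locants.

The oxazaborolidinium catalyst is defined as the enantiomer that leads from enone 5 to the ring configuration drawn for 6. Both catalyst enantiomers are commercial.

Step 1
Reactants: 1 (E)-but-2-enal (crotonaldehyde)
Product: 2 tri(propan-2-yl){[(1E)-buta-1,3-dien-1-yl]oxy}silane
Conditions: TIPSOTf, Et3N, Et2O, 0 °C to rt
Reagents that add atoms: triisopropylsilyl triflate, CC(C)[Si](OS(=O)(=O)C(F)(F)F)(C(C)C)C(C)C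
Why: O-silylation of the enal and γ-deprotonation by the amine (silyl dienol ether formation) should give mainly the (E)-dienol ether, the isomer that reacts in the cycloaddition.

Step 2
Reactants: 3 2-oxopropanal (methylglyoxal, 40% in water); 4 ethyl 2-(triphenyl-λ5-phosphanylidene)propanoate
Product: 5 ethyl (2E)-2-methyl-4-oxopent-2-enoate
Conditions: CH2Cl2/H2O, rt
Reagents that add atoms: none
Why: Wittig olefination of the stabilised ylide at the aldehyde carbonyl, which is far more electrophilic than the ketone, should give the (E)-alkene with the ester trans to the acetyl group.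

Step 3
Reactants: 2 tri(propan-2-yl){[(1E)-buta-1,3-dien-1-yl]oxy}silane; 5 ethyl (2E)-2-methyl-4-oxopent-2-enoate
Product: 6 ethyl (1R,5R,6S)-6-acetyl-1-methyl-5-{[tri(propan-2-yl)silyl]oxy}cyclohex-3-ene-1-carboxylate
Conditions: 2 (2 equiv), 3,3-diphenyl-1-(2-methylphenyl)tetrahydro-1H,3H-pyrrolo[1,2-c][1,3,2]oxazaborole·HNTf2 (20 mol %, enantiomer giving the drawn configuration of 6), CH2Cl2, −78 to −40 °C
Reagents that add atoms: none
Why: The protonated oxazaborolidine binds the ketone oxygen of 5 (the more basic carbonyl), so the LUMO coefficient is largest at the methyl- and ester-bearing β-carbon; the unsubstituted terminus of 2 (largest HOMO coefficient) bonds there (C6–C1) and the oxygenated terminus bonds to the α-carbon (C3–C2) in a concerted, asynchronous Diels–Alder cycloaddition. The closest known reaction type is the chiral-acid-catalysed enantioselective Diels–Alder reaction of acyclic enones with 1-silyloxy dienes. The cyclohexene ring is closed by intermolecular [4+2] cycloaddition, suprafacial on both partners, and both new sigma bonds are ring bonds. C1 (quaternary) and C2 (acetyl-bearing) are set together by the catalyst-shielded face of the dienophile, and their trans ester/acetyl relation is copied from the (E)-alkene; the silyloxy carbon C3 follows from the endo position of the complexed acetyl group and is erased later at ketone 12, so any exo adduct converges. The step needs regiocontrol (ketone over ester activation, reinforced by the silyloxy donor of 2), enantioface control (catalyst) and suppression of silyl-transfer catalysis (bulky triisopropylsilyl group).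

Step 4
Reactants: 6 ethyl (1R,5R,6S)-6-acetyl-1-methyl-5-{[tri(propan-2-yl)silyl]oxy}cyclohex-3-ene-1-carboxylate
Product: 7 1-[(1R,2R,6R)-6-(hydroxymethyl)-6-methyl-2-{[tri(propan-2-yl)silyl]oxy}cyclohex-3-en-1-yl]ethan-1-ol (both carbinol epimers)
Conditions: LiAlH4, THF, 0 °C
Reagents that add atoms: none
Why: Hydride reduction of ester and ketone by LiAlH4 leaves the silyl ether and the ring alkene untouched; the new carbinol centre forms as a mixture that is erased in step 5.

Step 5
Reactants: 7 1-[(1R,2R,6R)-6-(hydroxymethyl)-6-methyl-2-{[tri(propan-2-yl)silyl]oxy}cyclohex-3-en-1-yl]ethan-1-ol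
Product: 8 (1R,5R,6S)-6-acetyl-1-methyl-5-{[tri(propan-2-yl)silyl]oxy}cyclohex-3-ene-1-carbaldehyde
Conditions: (COCl)2, DMSO, CH2Cl2, −78 °C; then Et3N, −78 to 0 °C
Reagents that add atoms: none
Why: Swern oxidation activates both hydroxyls as alkoxysulfonium ions before the base is added, so the 1,4-diol should give the keto aldehyde and not a lactol or lactone, and the cold, brief contact with amine should leave the ketone α-centre untouched.

Step 6
Reactants: 8 (1R,5R,6S)-6-acetyl-1-methyl-5-{[tri(propan-2-yl)silyl]oxy}cyclohex-3-ene-1-carbaldehyde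
Product: 10 tri(propan-2-yl){[(1R,5S,6S)-5-ethenyl-5-methyl-6-(prop-1-en-2-yl)cyclohex-2-en-1-yl]oxy}silane, via vinyl ketone 9 (not isolated)
Conditions: Ph3PCH3Br, KOtBu, THF, 0 °C to rt
Reagents that add atoms: methylenetriphenylphosphorane, C=P(c1ccccc1)(c1ccccc1)c1ccccc1
Why: Double Wittig methylenation, first of the non-enolisable aldehyde and then of the methyl ketone, gives the vinyl and isopropenyl groups; the ylide enolises the ketone at a useful rate only towards its methyl group, so the ring stereocentres and the β-silyloxy group should survive.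

Step 7
Reactants: 10 tri(propan-2-yl){[(1R,5S,6S)-5-ethenyl-5-methyl-6-(prop-1-en-2-yl)cyclohex-2-en-1-yl]oxy}silane
Product: 11 (1R,5S,6S)-5-ethenyl-5-methyl-6-(prop-1-en-2-yl)cyclohex-2-en-1-ol
Conditions: Bu4NF, THF, rt
Reagents that add atoms: none
Why: Fluoride-induced cleavage of the silicon–oxygen bond (desilylation) frees the allylic alcohol without touching the three alkenes.

Step 8
Reactants: 11 (1R,5S,6S)-5-ethenyl-5-methyl-6-(prop-1-en-2-yl)cyclohex-2-en-1-ol
Product: 12 (5S,6S)-5-ethenyl-5-methyl-6-(prop-1-en-2-yl)cyclohex-2-en-1-one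
Conditions: Dess–Martin periodinane, NaHCO3, CH2Cl2, 0 °C to rt
Reagents that add atoms: none
Why: Dess–Martin oxidation of the allylic alcohol gives the conjugated enone under buffered, non-basic conditions, so the α-stereocentre should be kept and the isopropenyl double bond should not move into conjugation, a shift that would also build allylic strain against the quaternary carbon.

Step 9
Reactants: 12 (5S,6S)-5-ethenyl-5-methyl-6-(prop-1-en-2-yl)cyclohex-2-en-1-one; 13 2,2-dimethyl-1,3-dioxan-5-one
Product: 15 (2S,3S,6S)-3-ethenyl-6-(5-hydroxy-2,2-dimethyl-1,3-dioxan-5-yl)-3-methyl-2-(prop-1-en-2-yl)cyclohexan-1-one, via lithium enolate 14 (not isolated)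
Conditions: LiBH(sBu)3 (1.0 equiv), THF, −78 °C; then 13, −78 to −40 °C; aq NH4Cl
Reagents that add atoms: none
Why: Reductive aldol reaction: LiBH(sBu)3 adds hydride to the unsubstituted β-carbon (the carbonyl is shielded by its branched neighbour) and so gives the enolate only on the methylene side, and its addition to the electron-poor ketone 13 is reversible on warming, so the lithium-chelated aldolate with the new side chain equatorial and cis to the isopropenyl group should prevail and fix the C4 stereocentre.

Step 10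
Reactants: 15 (2S,3S,6S)-3-ethenyl-6-(5-hydroxy-2,2-dimethyl-1,3-dioxan-5-yl)-3-methyl-2-(prop-1-en-2-yl)cyclohexan-1-one
Product: 16 (1R,2S,3S,6R)-3-ethenyl-6-(5-hydroxy-2,2-dimethyl-1,3-dioxan-5-yl)-3-methyl-2-(prop-1-en-2-yl)cyclohexan-1-ol
Conditions: Me4NBH(OAc)3, MeCN/AcOH, −30 °C
Reagents that add atoms: none
Why: Hydroxyl-directed Evans–Saksena reduction: the tertiary hydroxyl exchanges onto boron and delivers hydride intramolecularly to the carbonyl face on the side of the equatorial side chain, which should give the equatorial C3 alcohol trans to both neighbours, whereas external hydride, hindered by the axial methyl group, would favour the other epimer.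

Step 11
Reactants: 16 (1R,2S,3S,6R)-3-ethenyl-6-(5-hydroxy-2,2-dimethyl-1,3-dioxan-5-yl)-3-methyl-2-(prop-1-en-2-yl)cyclohexan-1-ol
Product: 17 2-[(1R,2R,3S,4S)-4-ethenyl-2-hydroxy-4-methyl-3-(prop-1-en-2-yl)cyclohexyl]propane-1,2,3-triol
Conditions: AcOH/H2O (4:1), 40 °C
Reagents that add atoms: none
Why: Acid-catalysed hydrolysis of the isopropylidene acetal in aqueous acetic acid is mild enough to leave the 1,1-disubstituted alkene and the homoallylic alcohol unchanged.

Step 12
Reactants: 17 2-[(1R,2R,3S,4S)-4-ethenyl-2-hydroxy-4-methyl-3-(prop-1-en-2-yl)cyclohexyl]propane-1,2,3-triol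
Product: 18 2-[(1R,2R,3S,4S)-4-ethenyl-2-hydroxy-4-methyl-3-(prop-1-en-2-yl)cyclohexyl]-2-hydroxypropane-1,3-diyl diacetate (CNP0273389.1)
Conditions: AcCl (2.1 equiv), 2,4,6-collidine, CH2Cl2, −78 °C
Reagents that add atoms: acetyl chloride, CC(=O)Cl
Why: Sterically controlled acetylation at low temperature should acylate only the two primary hydroxyls, because the secondary hydroxyl is flanked by two branched carbons and the tertiary one is unreactive.

Compound list
1 | (E)-but-2-enal (crotonaldehyde) | C/C=C/C=O | starting material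
2 | tri(propan-2-yl){[(1E)-buta-1,3-dien-1-yl]oxy}silane | C=C/C=C/O[Si](C(C)C)(C(C)C)C(C)C | intermediate
3 | 2-oxopropanal (methylglyoxal) | CC(=O)C=O | starting material
4 | ethyl 2-(triphenyl-λ5-phosphanylidene)propanoate | CCOC(=O)C(C)=P(c1ccccc1)(c1ccccc1)c1ccccc1 | starting material
5 | ethyl (2E)-2-methyl-4-oxopent-2-enoate | CCOC(=O)/C(C)=C/C(C)=O | intermediate
6 | ethyl (1R,5R,6S)-6-acetyl-1-methyl-5-{[tri(propan-2-yl)silyl]oxy}cyclohex-3-ene-1-carboxylate (silyloxy cis to acetyl, trans to ester) | CCOC(=O)[C@]1(C)CC=C[C@@H](O[Si](C(C)C)(C(C)C)C(C)C)[C@H]1C(C)=O | intermediate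
7 | 1-[(1R,2R,6R)-6-(hydroxymethyl)-6-methyl-2-{[tri(propan-2-yl)silyl]oxy}cyclohex-3-en-1-yl]ethan-1-ol (both carbinol epimers) | OC[C@]1(C)CC=C[C@@H](O[Si](C(C)C)(C(C)C)C(C)C)[C@H]1C(C)O | intermediate
8 | (1R,5R,6S)-6-acetyl-1-methyl-5-{[tri(propan-2-yl)silyl]oxy}cyclohex-3-ene-1-carbaldehyde | O=C[C@]1(C)CC=C[C@@H](O[Si](C(C)C)(C(C)C)C(C)C)[C@H]1C(C)=O | intermediate
9 | 1-[(1S,2R,6S)-6-ethenyl-6-methyl-2-{[tri(propan-2-yl)silyl]oxy}cyclohex-3-en-1-yl]ethan-1-one | C=C[C@]1(C)CC=C[C@@H](O[Si](C(C)C)(C(C)C)C(C)C)[C@H]1C(C)=O | intermediate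
10 | tri(propan-2-yl){[(1R,5S,6S)-5-ethenyl-5-methyl-6-(prop-1-en-2-yl)cyclohex-2-en-1-yl]oxy}silane | C=C[C@]1(C)CC=C[C@@H](O[Si](C(C)C)(C(C)C)C(C)C)[C@H]1C(C)=C | intermediate
11 | (1R,5S,6S)-5-ethenyl-5-methyl-6-(prop-1-en-2-yl)cyclohex-2-en-1-ol | C=C[C@]1(C)CC=C[C@@H](O)[C@H]1C(C)=C | intermediate
12 | (5S,6S)-5-ethenyl-5-methyl-6-(prop-1-en-2-yl)cyclohex-2-en-1-one | C=C[C@]1(C)CC=CC(=O)[C@H]1C(C)=C | intermediate
13 | 2,2-dimethyl-1,3-dioxan-5-one | CC1(C)OCC(=O)CO1 | starting material
14 | lithium (5S,6S)-5-ethenyl-5-methyl-6-(prop-1-en-2-yl)cyclohex-1-en-1-olate | C=C[C@]1(C)CCC=C([O-])[C@H]1C(C)=C.[Li+] | intermediate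
15 | (2S,3S,6S)-3-ethenyl-6-(5-hydroxy-2,2-dimethyl-1,3-dioxan-5-yl)-3-methyl-2-(prop-1-en-2-yl)cyclohexan-1-one | C=C[C@]1(C)CC[C@@H](C2(O)COC(C)(C)OC2)C(=O)[C@H]1C(C)=C | intermediate
16 | (1R,2S,3S,6R)-3-ethenyl-6-(5-hydroxy-2,2-dimethyl-1,3-dioxan-5-yl)-3-methyl-2-(prop-1-en-2-yl)cyclohexan-1-ol | C=C[C@]1(C)CC[C@@H](C2(O)COC(C)(C)OC2)[C@H](O)[C@H]1C(C)=C | intermediate
17 | 2-[(1R,2R,3S,4S)-4-ethenyl-2-hydroxy-4-methyl-3-(prop-1-en-2-yl)cyclohexyl]propane-1,2,3-triol | C=C[C@]1(C)CC[C@@H](C(O)(CO)CO)[C@H](O)[C@H]1C(C)=C | intermediate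
18 | 2-[(1R,2R,3S,4S)-4-ethenyl-2-hydroxy-4-methyl-3-(prop-1-en-2-yl)cyclohexyl]-2-hydroxypropane-1,3-diyl diacetate | C=C[C@]1(C)CC[C@@H](C(O)(COC(C)=O)COC(C)=O)[C@H](O)[C@H]1C(=C)C | target

Total step count: 12.
Longest linear sequence: 11 steps (1 → 2 → 6 → 7 → 8 → 10 → 11 → 12 → 15 → 16 → 17 → 18; step 2 is the side branch).

Steps most likely to fail

Step 3. What may go wrong: weak facial discrimination of the trisubstituted, doubly activated alkene; silyl transfer to the catalyst, which opens an achiral Lewis acid pathway; or interception after the first bond as an open-chain Mukaiyama–Michael product. Fallback (sets out from 2 and 4, comes back at 7): the dienophile is changed to an aldehyde, so that covalent iminium catalysis replaces Lewis acid complexation. Wittig reaction of 4 with 2,2-dimethoxyacetaldehyde should give ethyl (2E)-4,4-dimethoxy-2-methylbut-2-enoate F1, and aqueous acid should free ethyl (2E)-2-methyl-4-oxobut-2-enoate F2. Cycloaddition of F2 with 2 under a second-generation MacMillan imidazolidinone (5-benzyl-2-tert-butyl-3-methylimidazolidin-4-one trifluoroacetate, enantiomer chosen for the same face) should give ethyl (1R,5R,6S)-6-formyl-1-methyl-5-{[tri(propan-2-yl)silyl]oxy}cyclohex-3-ene-1-carboxylate F3; the iminium carbon sits where the acetyl group was, so the regiochemistry is unchanged. MeMgBr at −78 °C should add to the aldehyde to give ethyl (1R,5R,6R)-6-(1-hydroxyethyl)-1-methyl-5-{[tri(propan-2-yl)silyl]oxy}cyclohex-3-ene-1-carboxylate F4, and LiAlH4 reduction of its ester rejoins the route at diol 7.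

Step 9. What may go wrong: proton transfer from the enolisable ketone 13 to the enolate in place of carbon–carbon bond formation, or kinetic attack that leaves the side chain axial (trans to the isopropenyl group) without equilibration.

Step 10. What may go wrong: hydride delivery to the wrong carbonyl face, giving the axial C3 alcohol, if exchange onto the hindered tertiary hydroxyl is slow and free borohydride reacts first. Fallback (sets out from 15, comes back at 16): single-electron reduction with SmI2, MeOH, THF, −78 °C. The ketyl is held on samarium chelated by the tertiary hydroxyl and is protonated to the more stable equatorial carbinol, so the outcome no longer depends on the direction of hydride approach. No new compound is formed.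

Further compounds
F1 | step 3 | ethyl (2E)-4,4-dimethoxy-2-methylbut-2-enoate | CCOC(=O)/C(C)=C/C(OC)OC
F2 | step 3 | ethyl (2E)-2-methyl-4-oxobut-2-enoate | CCOC(=O)/C(C)=C/C=O
F3 | step 3 | ethyl (1R,5R,6S)-6-formyl-1-methyl-5-{[tri(propan-2-yl)silyl]oxy}cyclohex-3-ene-1-carboxylate | CCOC(=O)[C@]1(C)CC=C[C@@H](O[Si](C(C)C)(C(C)C)C(C)C)[C@H]1C=O
F4 | step 3 | ethyl (1R,5R,6R)-6-(1-hydroxyethyl)-1-methyl-5-{[tri(propan-2-yl)silyl]oxy}cyclohex-3-ene-1-carboxylate (both carbinol epimers) | CCOC(=O)[C@]1(C)CC=C[C@@H](O[Si](C(C)C)(C(C)C)C(C)C)[C@H]1C(C)O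
F0 | step 10 | none | none
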